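Numbering follows the lactone: C1 is the carbonyl carbon and C24 the OCH2 carbon. The target is one 25-membered ring (C1 to C24 plus the ring oxygen) with no stereocentre.
Retrosynthesis: two phenylsulfonyl groups are placed on C17, then C16–C17 and C17–C18 are cut together so that C17 leaves as bis(phenylsulfonyl)methane. The C1–O ester bond is cut last, giving a C1–C16 omega-bromo acid and a C18–C24 omega-bromo alcohol.
Enabling feature: C2 through C23 of the ring are all unsubstituted CH2 groups, so one of them, C17, can enter as an acidic CH2 that is alkylated on both sides and later returned to CH2.
Forward order: the chain is joined first through the ester oxygen, the single ring then closes by double alkylation at C17, and both sulfonyl groups are removed at the end. All three starting materials are catalogue compounds.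
Stereochemistry: none has to be set. C17 is a stereocentre only in a racemic mono-sulfone that forms and is consumed within the last step.

Key step: step 2

Step 1
Reactants: 1 16-bromohexadecanoic acid; 2 7-bromoheptan-1-ol
Product: 3 7-bromoheptyl 16-bromohexadecanoate
Conditions: DCC (1.1 equiv), DMAP (0.1 equiv), CH2Cl2, 0 °C to rt
Reagents that add atoms: none
Why: Steglich esterification: DCC activates acid 1 as its O-acylisourea, DMAP passes the acyl group on to the unhindered primary alcohol 2, and both primary C–Br bonds are inert to these neutral conditions at room temperature.

Step 2
Reactants: 3 7-bromoheptyl 16-bromohexadecanoate; 4 bis(phenylsulfonyl)methane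
Product: 7 17,17-bis(phenylsulfonyl)tetracosan-24-olide, via acid-end monoalkylated bromo ester 5 (not isolated), via alcohol-end monoalkylated bromo ester 6 (not isolated)
Conditions: Cs2CO3 (5 equiv), dry DMF, 70 °C; equimolar 3 and 4 in DMF added by syringe pump over 24 h (final concentration about 2 mM), then 24 h at 70 °C
Reagents that add atoms: none
Why: Cs2CO3 deprotonates 4, a carbon acid comparable to a 1,3-diketone, and the bis-sulfonyl carbanion displaces one primary bromide of 3 by SN2 to give 5 or 6; a second deprotonation then lets the now tertiary carbanion displace the remaining bromide of the same molecule, so that C16–C17 and C17–C18 are both formed in this operation. The closest known reaction type is the double alkylation of active-methylene compounds (bis(phenylsulfonyl)methane, malonates, TosMIC) with alpha,omega-dihalides under pseudo-high dilution to give carbocycles up to large rings. The single ring closes in a 25-exo-tet mode, the bromide departing outside the forming 25-membered ring, and 5 and 6 converge on the same macrocycle, so it does not matter which bromide reacts first. No stereocentre is created, because C17 carries two identical phenylsulfonyl groups. The step needs ring closure to win over chain extension and over capping of both bromides by two molecules of 4, and it needs C-alkylation to win over attack at the ester; the first is secured by feeding equimolar 3 and 4 slowly into dilute base so that neither accumulates and by the unbranched, strain-free all-CH2 tether with two unhindered primary bromides, the second by the soft, weakly basic carbanion and the carbonate base, neither of which enolises or cleaves an ester flanked by plain CH2 groups.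

Step 3
Reactants: 7 17,17-bis(phenylsulfonyl)tetracosan-24-olide
Product: 9 24-tetracosanolide, via 17-(phenylsulfonyl)tetracosan-24-olide 8 (not isolated)
Conditions: SmI2 (divalent samarium, 0.1 M in THF, 8 equiv), HMPA, MeOH (4 equiv), THF, −20 °C to 0 °C; aq. NH4Cl
Reagents that add atoms: none
Why: Reductive desulfonylation by single-electron transfer: SmI2 activated by HMPA cleaves each C–SO2Ph bond to benzenesulfinate and a carbon-centred radical that is reduced further and protonated by methanol, the first cleavage (assisted by the second sulfonyl group) giving racemic 8 and the second leaving C17 as CH2, while an unactivated lactone should not be reduced by this reagent at low temperature.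

Compound list
1 | 16-bromohexadecanoic acid | OC(=O)CCCCCCCCCCCCCCCBr | starting material
2 | 7-bromoheptan-1-ol | OCCCCCCCBr | starting material
3 | 7-bromoheptyl 16-bromohexadecanoate | BrCCCCCCCCCCCCCCCC(=O)OCCCCCCCBr | intermediate
4 | bis(phenylsulfonyl)methane | O=S(=O)(CS(=O)(=O)c1ccccc1)c1ccccc1 | starting material
5 | 7-bromoheptyl 17,17-bis(phenylsulfonyl)heptadecanoate (acid-end monoalkylated bromo ester, formed in the flask) | BrCCCCCCCOC(=O)CCCCCCCCCCCCCCCC(S(=O)(=O)c1ccccc1)S(=O)(=O)c1ccccc1 | intermediate
6 | 8,8-bis(phenylsulfonyl)octyl 16-bromohexadecanoate (alcohol-end monoalkylated bromo ester, formed in the flask) | BrCCCCCCCCCCCCCCCC(=O)OCCCCCCCC(S(=O)(=O)c1ccccc1)S(=O)(=O)c1ccccc1 | intermediate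
7 | 17,17-bis(phenylsulfonyl)tetracosan-24-olide | O=C1CCCCCCCCCCCCCCCC(S(=O)(=O)c2ccccc2)(S(=O)(=O)c2ccccc2)CCCCCCCO1 | intermediate
8 | 17-(phenylsulfonyl)tetracosan-24-olide (racemic, formed in the flask) | O=C1CCCCCCCCCCCCCCCC(S(=O)(=O)c2ccccc2)CCCCCCCO1 | intermediate
9 | 24-tetracosanolide (oxacyclopentacosan-2-one) | O=C1CCCCCCCCCCCCCCCCCCCCCCCO1 | target

Total step count: 3
Longest linear sequence: 3 steps (1 or 2 to 3, then 7, then 9)

Steps most likely to fail

Step 2. The risk is that intermolecular alkylation outruns ring closure. The tertiary carbanion of 5 or 6 is more hindered than the free anion of 4, so a second molecule of 4 may cap the remaining bromide, or a second molecule of 3 may extend the chain, before the 25-membered ring closes. The fallback sets out from 2 and 4 and returns to the route at 7; it separates the intermolecular and the intramolecular alkylation. An excess of 4 (about 3 equiv, the surplus being recoverable) would be alkylated with 2 using K2CO3 in DMF at 60 °C. This should give 8,8-bis(phenylsulfonyl)octan-1-ol F1, the far less acidic hydroxyl group remaining untouched. Steglich esterification of F1 with 1 (DCC, DMAP, CH2Cl2) should then deliver 6 as an isolated compound. Slow addition of 6 alone to Cs2CO3 in DMF at 70 to 80 °C would close the ring to 7 with no free linchpin present to intercept the bromide.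

Step 3. The risk is that reduction stalls after the first C–S cleavage, because the remaining secondary alkyl phenyl sulfone accepts an electron only reluctantly, or that forcing the reduction transfers an electron to the lactone carbonyl and opens the ring. The fallback sets out from 3 and returns to the route at 9; it replaces the C17 activating groups by ones that are removed hydrolytically. Equimolar 3 and TosMIC (p-toluenesulfonylmethyl isocyanide) would be fed slowly into NaH in DMF at room temperature. Through the same two C–C bonds this should give racemic 17-isocyano-17-(4-methylphenylsulfonyl)tetracosan-24-olide F2. Brief treatment with concentrated aqueous HCl in CH2Cl2/Et2O should hydrolyse the alpha-sulfonyl isocyanide to 17-oxotetracosan-24-olide F3. Condensation with p-toluenesulfonyl hydrazide in ethanol should give 17-(4-methylphenylsulfonylhydrazono)tetracosan-24-olide F4. Reduction of F4 with catecholborane in CHCl3 at 0 °C, followed by NaOAc·3H2O at reflux, should leave C17 as CH2 and give 9 under conditions an ester tolerates.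

Step 1. The risk is O-to-N acyl migration in the O-acylisourea to an unreactive N-acylurea, or slow N-alkylation of DMAP by the primary bromides; either would lower conversion and complicate purification. The fallback sets out from 1 and returns to the route at 3. Acid 1 would be converted with oxalyl chloride and catalytic DMF in CH2Cl2 into 16-bromohexadecanoyl chloride F5. After evaporation, F5 would be added to 2 and pyridine in CH2Cl2 at 0 °C, which should give 3 without any carbodiimide or nucleophilic catalyst.

Further compounds
F1 | step 2 | 8,8-bis(phenylsulfonyl)octan-1-ol | OCCCCCCCC(S(=O)(=O)c1ccccc1)S(=O)(=O)c1ccccc1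
F2 | step 3 | 17-isocyano-17-(4-methylphenylsulfonyl)tetracosan-24-olide (racemic) | O=C1CCCCCCCCCCCCCCCC([N+]#[C-])(S(=O)(=O)c2ccc(C)cc2)CCCCCCCO1
F3 | step 3 | 17-oxotetracosan-24-olide | O=C1CCCCCCCCCCCCCCCC(=O)CCCCCCCO1
F4 | step 3 | 17-(4-methylphenylsulfonylhydrazono)tetracosan-24-olide | O=C1CCCCCCCCCCCCCCCC(=NNS(=O)(=O)c2ccc(C)cc2)CCCCCCCO1
F5 | step 1 | 16-bromohexadecanoyl chloride | O=C(Cl)CCCCCCCCCCCCCCCBr
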